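**Plan**

1. Numbering used throughout (germacranolide numbering): ten-membered ring C1–C10; lactone O–C6, C7, C11(=C13H2), C12(=O); C14 = CHO on C10; C15 = CH2OH on C4; ester on O8. The retrosynthesis removes the O8 acyl group and the protecting groups, opens the lactone C12–O bond, then cuts C11–C12 and C6–C7 together (C12 leaves as CO2), which opens the ten-membered ring to an acyclic allenyl enal. That chain is cut at C1=C10 and C4=C5 (two Horner–Wadsworth–Emmons olefinations).
2. Enabling feature: the α-methylene lactone is a 2-carboxyallyl unit (C13=C11(C12)–C7) bonded to the carbinol carbon C6. A terminal allene C7=C11=C13 can take up CO2 at C11 on zerovalent nickel, and the allylnickel so formed can add through C7 to a C6 aldehyde. Both ring alkenes (C1=C10, C4=C5) are cis within the ring and fold the chain.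
3. Forward: right fragment (C7–C11, C14) from a succinate ynone; left fragment (C1–C6, C15) from triethyl phosphonoacetate; union at C1=C10; adjustment to allenyl enal 23; the key step closes the ten-membered carbocycle, lactonisation then closes the five-membered ring; acylation of O8 and deprotection finish.
4. Stereochemistry: C8 by Noyori transfer hydrogenation (catalyst control); both trisubstituted alkenes by E-selective olefination; C6 and C7 in the key step relative to C8 (chair-like allyl transfer gives 6,7-anti, hence the trans-lactone; bond formation anti to C8–C9); the acyl stereocentre comes from (2R)-2-methylbutanoic acid.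

Key step: step 16

Remark on the chemistry: compounds 10 and 28 are taken as purchasable; nickel complex 24 is drawn without its DBU ligands; TBS = tert-butyldimethylsilyl, TBDPS = tert-butyldiphenylsilyl, PMB = 4-methoxybenzyl.

**Route**

Step 1
Reactants: 1 ethyl 4-chloro-4-oxobutanoate; 2 bis(trimethylsilyl)acetylene
Product: 3 ethyl 4-oxo-6-(trimethylsilyl)hex-5-ynoate
Conditions: AlCl3, CH2Cl2, 0 °C
Reagents that add atoms: none
Why: Friedel–Crafts-type acylation of the alkynylsilane (ipso substitution with loss of Me3SiCl) should give the ynone that carries C8 (carbonyl), C7/C11 (alkyne) and C9, C10, C14 (ester chain).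

Step 2
Reactants: 3
Product: 5 (5R)-5-[(trimethylsilyl)ethynyl]oxolan-2-one, via hydroxy ester 4 (not isolated)
Conditions: Ru[(R,R)-TsDPEN](p-cymene) (1 mol %), i-PrOH, 25 °C; then PPTS (cat.), toluene, 60 °C
Reagents that add atoms: none
Why: Noyori asymmetric transfer hydrogenation of the alkynyl ketone should set C8 as (R) by catalyst control (the alkyne takes the place of the aryl group of the usual substrates), and the γ-hydroxy ester should close to the lactone, which ties O8 and C14 into one temporary ring.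

Step 3
Reactants: 5
Product: 6 diethyl {(5R)-2-oxo-5-[(trimethylsilyl)ethynyl]oxolan-3-yl}phosphonate (both C3 epimers)
Conditions: LiN(i-Pr)2 (1.1 equiv), THF, −78 °C; ClP(O)(OEt)2; LiN(i-Pr)2 (2.2 equiv), −78 → 0 °C; AcOH
Reagents that add atoms: diethyl chlorophosphate, CCOP(=O)(Cl)OCC
Why: O-phosphorylation of the lactone enolate followed by base-induced 1,3-phosphorus shift (enol phosphate to α-phosphono lactone rearrangement) should give the olefination reagent; the new centre at C10 disappears in step 9.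

Step 4
Reactants: 7 triethyl phosphonoacetate; 8 2-(2-bromoethyl)-1,3-dioxolane
Product: 9 ethyl 2-(diethoxyphosphoryl)-4-(1,3-dioxolan-2-yl)butanoate (racemic)
Conditions: NaH, DMSO, 20 → 60 °C
Reagents that add atoms: none
Why: SN2 alkylation of the phosphonoacetate anion with the primary bromide should attach C3–C2–C1 (C1 masked as dioxolane) to C4.

Step 5
Reactants: 9; 10 2-[(4-methoxyphenyl)methoxy]acetaldehyde
Product: 11 ethyl (2E)-2-[2-(1,3-dioxolan-2-yl)ethyl]-4-(PMB-oxy)but-2-enoate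
Conditions: LiCl, DBU, MeCN, 0 → 20 °C
Reagents that add atoms: none
Why: Horner–Wadsworth–Emmons olefination under Masamune–Roush conditions should give the C4=C5 alkene with the ester carbon C15 trans to C6 (E, adduct equilibration before elimination), which places C3 cis to C6 as the ring requires.

Step 6
Reactants: 11
Product: 12 (2E)-2-[2-(1,3-dioxolan-2-yl)ethyl]-4-(PMB-oxy)but-2-en-1-ol
Conditions: i-Bu2AlH (2.2 equiv), CH2Cl2, −78 °C; Rochelle salt work-up
Reagents that add atoms: none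
Why: 1,2-reduction of the enoate by the aluminium hydride should give the allylic alcohol at C15 and leave acetal, PMB ether and alkene geometry untouched.

Step 7
Reactants: 12
Product: 13 tert-butyl{[(2E)-2-[2-(1,3-dioxolan-2-yl)ethyl]-4-(PMB-oxy)but-2-en-1-yl]oxy}diphenylsilane
Conditions: TBDPSCl, imidazole, DMF, 20 °C
Reagents that add atoms: tert-butyl(chloro)diphenylsilane, CC(C)(C)[Si](Cl)(c1ccccc1)c1ccccc1
Why: silylation of the primary alcohol should install an acid-stable group on O15 that lasts to the final step.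

Step 8
Reactants: 13
Product: 14 (4E)-6-(PMB-oxy)-4-[(TBDPS-oxy)methyl]hex-4-enal
Conditions: AcOH/H2O/THF (3:1:1), 45 °C
Reagents that add atoms: water, O
Why: acid hydrolysis of the dioxolane should free the C1 aldehyde, the PMB and TBDPS ethers being stable under these conditions.

Step 9
Reactants: 6; 14
Product: 15 (3E,5R)-3-{(4E)-6-(PMB-oxy)-4-[(TBDPS-oxy)methyl]hex-4-en-1-ylidene}-5-[(trimethylsilyl)ethynyl]oxolan-2-one
Conditions: NaH, THF, 0 → 20 °C
Reagents that add atoms: none
Why: Horner–Wadsworth–Emmons olefination of the α-phosphono lactone should give the exocyclic C1=C10 alkene with C2 trans to the lactone carbonyl C14 (E) and therefore cis to C9, the less strained arrangement of the alkylidene lactone.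

Step 10
Reactants: 15
Product: 17 (2E,6E)-N-methoxy-N-methyl-8-(PMB-oxy)-2-[(2R)-2-(TBS-oxy)-4-(trimethylsilyl)but-3-yn-1-yl]-6-[(TBDPS-oxy)methyl]octa-2,6-dienamide, via hydroxy amide 16 (not isolated)
Conditions: MeNH(OMe)·HCl, Me3Al, CH2Cl2, 0 → 20 °C; then TBSOTf, 2,6-lutidine, CH2Cl2, −78 °C
Reagents that add atoms: N,O-dimethylhydroxylamine hydrochloride, CNOC.Cl; tert-butyldimethylsilyl trifluoromethanesulfonate, CC(C)(C)[Si](C)(C)OS(=O)(=O)C(F)(F)F
Why: Weinreb aminolysis by the aluminium amide should open the temporary lactone, and immediate silylation of the freed C8 hydroxyl should prevent relactonisation; C8 is not touched.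

Step 11
Reactants: 17
Product: 18 (2E,6E)-8-(PMB-oxy)-2-[(2R)-2-(TBS-oxy)-4-(trimethylsilyl)but-3-yn-1-yl]-6-[(TBDPS-oxy)methyl]octa-2,6-dienal
Conditions: i-Bu2AlH, THF, −78 °C; Rochelle salt work-up
Reagents that add atoms: none
Why: reduction of the Weinreb amide should stop at the aldehyde through the chelated tetrahedral intermediate and give the C14 enal with the C1=C10 geometry retained.

Step 12
Reactants: 18
Product: 20 dimethyl acetal of (2E,6E)-8-(PMB-oxy)-2-[(2R)-2-(TBS-oxy)but-3-yn-1-yl]-6-[(TBDPS-oxy)methyl]octa-2,6-dienal, via silylalkyne acetal 19 (not isolated)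
Conditions: HC(OMe)3, PPTS (cat.), MeOH, 20 °C; then K2CO3, 20 °C
Reagents that add atoms: trimethyl orthoformate, COC(OC)OC; methanol, CO
Why: acetalisation should mask C14 so that C6 will be the only aldehyde in the key step, and base methanolysis of the C–Si bond should then free the terminal alkyne.

Step 13
Reactants: 20
Product: 21 dimethyl acetal of (2E,6E)-8-(PMB-oxy)-2-[(2R)-2-(TBS-oxy)penta-3,4-dien-1-yl]-6-[(TBDPS-oxy)methyl]octa-2,6-dienal
Conditions: (CH2O)n, CuI (0.5 equiv), Cy2NH (1.8 equiv), 1,4-dioxane, reflux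
Reagents that add atoms: paraformaldehyde (as formaldehyde), C=O
Why: Crabbé homologation (Mannich propargylamine, then copper-mediated 1,5-hydride shift and elimination of the imine) should turn the terminal alkyne into the terminal allene C7=C11=C13, with C8 not involved.

Step 14
Reactants: 21
Product: 22 (2E,6E)-8,8-dimethoxy-7-[(2R)-2-(TBS-oxy)penta-3,4-dien-1-yl]-3-[(TBDPS-oxy)methyl]octa-2,6-dien-1-ol
Conditions: DDQ, CH2Cl2/pH 7 phosphate buffer (10:1), 0 °C
Reagents that add atoms: none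
Why: oxidative cleavage of the PMB ether (benzylic hydride abstraction, hydrolysis of the oxocarbenium ion) should free the C6 hydroxyl while the buffer protects the acetal and the silyl ethers.

Step 15
Reactants: 22
Product: 23 (2E,6E)-8,8-dimethoxy-7-[(2R)-2-(TBS-oxy)penta-3,4-dien-1-yl]-3-[(TBDPS-oxy)methyl]octa-2,6-dienal
Conditions: Dess–Martin periodinane, NaHCO3, CH2Cl2, 0 °C
Reagents that add atoms: none
Why: Dess–Martin oxidation under buffered, non-isomerising conditions should give the C6 enal with C3 still cis to C6.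

Step 16
Reactants: 23
Product: 25 2-[(1S,2R,3E,7E,10R)-8-(dimethoxymethyl)-2-hydroxy-10-(TBS-oxy)-4-[(TBDPS-oxy)methyl]cyclodeca-3,7-dien-1-yl]prop-2-enoic acid, via nickelalactone 24 (not isolated)
Conditions: Ni(cod)2 (1.2 equiv), DBU (4 equiv), CO2 (1 atm), THF, 0 °C, 23 added over 8 h to 0.003 M; then 20 °C; cold aq. HCl (0.2 M) to pH 4
Reagents that add atoms: carbon dioxide, O=C=O
Why: Proposed new method: zerovalent nickel should couple the terminal C11=C13 π-bond of the allene with CO2 by oxidative cyclisation, which forms C11–C12 and gives nickelalactone 24, a σ/π-allylnickel carboxylate; its γ-carbon C7 should then add to the tethered aldehyde carbon C6 through a six-membered chair-like array (Ni–C13–C11–C7···C6=O), which forms C6–C7 and closes the ten-membered carbocycle by exo attack on the carbonyl (10-exo-trig). The closest known reaction type is the nickel-mediated sequential addition of CO2 and an aldehyde to a terminal allene with DBU as ligand, known between two molecules and, for allenyl aldehydes, in closures to five- and six-membered rings; the extension to a ten-membered ring is the untested part and is argued from the persistence of the nickelalactone, high dilution and the two cis ring alkenes that hold C6 near C7. C6 and C7: the allyl unit should react in its syn form (C8 trans to C13) with the enal chain equatorial in the chair, which gives the 6,7-anti adduct, the one that leads to the trans-fused lactone. C7 relative to C8: 1,3-allylic strain against the C12 carboxylate should turn H8 into the allyl plane, and C6 should bond anti to the C8–C9 bond with the silyloxy group outside, giving (6R,7S,8R) in the germacranolide numbering of 25. The step needs attack at C7 and not at C13 (secured by the cyclic transition state with nickel on C13), 1,2- and not 1,4-addition to the enal, and a single free aldehyde (C14 is an acetal).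

Step 17
Reactants: 25
Product: 26 (3aS,4R,6E,10E,11aR)-6-(dimethoxymethyl)-3-methylidene-4-(TBS-oxy)-10-[(TBDPS-oxy)methyl]-3a,4,5,8,9,11a-hexahydrocyclodeca[b]furan-2(3H)-one
Conditions: EDC·HCl, DMAP (cat.), CH2Cl2, 0 → 20 °C
Reagents that add atoms: none
Why: carbodiimide activation of the acrylic acid and attack by the C6 hydroxyl (5-exo-trig lactonisation) should close the γ-lactone, the trans ring fusion following from the anti C6/C7 configuration.

Step 18
Reactants: 26
Product: 27 (3aR,4R,6E,10E,11aR)-6-(dimethoxymethyl)-4-hydroxy-3-methylidene-10-[(TBDPS-oxy)methyl]-3a,4,5,8,9,11a-hexahydrocyclodeca[b]furan-2(3H)-one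
Conditions: HF·pyridine, pyridine, THF, 0 → 20 °C
Reagents that add atoms: none
Why: fluoride-mediated cleavage of the secondary TBS ether should be faster than that of the bulkier primary TBDPS ether, and the buffered water-free medium should leave the acetal intact.

Step 19
Reactants: 27; 28 (2R)-2-methylbutanoic acid
Product: 29 (3aR,4R,6E,10E,11aR)-6-(dimethoxymethyl)-3-methylidene-2-oxo-10-[(TBDPS-oxy)methyl]-2,3,3a,4,5,8,9,11a-octahydrocyclodeca[b]furan-4-yl (2R)-2-methylbutanoate
Conditions: DCC, DMAP (cat.), CH2Cl2, 0 → 20 °C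
Reagents that add atoms: none
Why: Steglich esterification should acylate O8 without touching the C8–O bond, the acyl stereocentre coming unchanged from 28.

Step 20
Reactants: 29
Product: 30 (3aR,4R,6E,10E,11aR)-6-formyl-10-(hydroxymethyl)-3-methylidene-2-oxo-2,3,3a,4,5,8,9,11a-octahydrocyclodeca[b]furan-4-yl (2R)-2-methylbutanoate
Conditions: aq. HF (48 %), MeCN, 0 → 20 °C
Reagents that add atoms: water, O
Why: aqueous HF should cleave the primary TBDPS ether and hydrolyse the α,β-unsaturated dimethyl acetal to the C14 enal in one operation, with lactone, ester and stereocentres unaffected.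

**Compound list**

1 | ethyl 4-chloro-4-oxobutanoate | CCOC(=O)CCC(Cl)=O | starting material
2 | bis(trimethylsilyl)acetylene | C[Si](C)(C)C#C[Si](C)(C)C | starting material
3 | ethyl 4-oxo-6-(trimethylsilyl)hex-5-ynoate | CCOC(=O)CCC(=O)C#C[Si](C)(C)C | intermediate
4 | ethyl (4R)-4-hydroxy-6-(trimethylsilyl)hex-5-ynoate | CCOC(=O)CC[C@@H](O)C#C[Si](C)(C)C | intermediate
5 | (5R)-5-[(trimethylsilyl)ethynyl]oxolan-2-one | C[Si](C)(C)C#C[C@H]1CCC(=O)O1 | intermediate
6 | diethyl {(5R)-2-oxo-5-[(trimethylsilyl)ethynyl]oxolan-3-yl}phosphonate | C[Si](C)(C)C#C[C@H]1CC(P(=O)(OCC)OCC)C(=O)O1 | intermediate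
7 | triethyl phosphonoacetate | CCOC(=O)CP(=O)(OCC)OCC | starting material
8 | 2-(2-bromoethyl)-1,3-dioxolane | BrCCC1OCCO1 | starting material
9 | ethyl 2-(diethoxyphosphoryl)-4-(1,3-dioxolan-2-yl)butanoate | CCOC(=O)C(CCC1OCCO1)P(=O)(OCC)OCC | intermediate
10 | 2-[(4-methoxyphenyl)methoxy]acetaldehyde | COc1ccc(COCC=O)cc1 | starting material
11 | ethyl (2E)-2-[2-(1,3-dioxolan-2-yl)ethyl]-4-(PMB-oxy)but-2-enoate | CCOC(=O)/C(CCC1OCCO1)=C/COCc1ccc(OC)cc1 | intermediate
12 | (2E)-2-[2-(1,3-dioxolan-2-yl)ethyl]-4-(PMB-oxy)but-2-en-1-ol | OC/C(CCC1OCCO1)=C/COCc1ccc(OC)cc1 | intermediate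
13 | TBDPS ether of 12 | CC(C)(C)[Si](OC/C(CCC1OCCO1)=C/COCc1ccc(OC)cc1)(c1ccccc1)c1ccccc1 | intermediate
14 | (4E)-6-(PMB-oxy)-4-[(TBDPS-oxy)methyl]hex-4-enal | O=CCC/C(CO[Si](c1ccccc1)(c1ccccc1)C(C)(C)C)=C\COCc1ccc(OC)cc1 | intermediate
15 | (3E,5R)-3-{(4E)-6-(PMB-oxy)-4-[(TBDPS-oxy)methyl]hex-4-en-1-ylidene}-5-[(trimethylsilyl)ethynyl]oxolan-2-one | C[Si](C)(C)C#C[C@H]1C/C(=C\CC/C(CO[Si](c2ccccc2)(c2ccccc2)C(C)(C)C)=C\COCc2ccc(OC)cc2)C(=O)O1 | intermediate
16 | (2E,6E)-2-[(2R)-2-hydroxy-4-(trimethylsilyl)but-3-yn-1-yl]-N-methoxy-N-methyl-8-(PMB-oxy)-6-[(TBDPS-oxy)methyl]octa-2,6-dienamide | CON(C)C(=O)/C(C[C@@H](O)C#C[Si](C)(C)C)=C/CC/C(CO[Si](c1ccccc1)(c1ccccc1)C(C)(C)C)=C\COCc1ccc(OC)cc1 | intermediate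
17 | TBS ether of 16 at O8 | CON(C)C(=O)/C(C[C@@H](O[Si](C)(C)C(C)(C)C)C#C[Si](C)(C)C)=C/CC/C(CO[Si](c1ccccc1)(c1ccccc1)C(C)(C)C)=C\COCc1ccc(OC)cc1 | intermediate
18 | (2E,6E)-8-(PMB-oxy)-2-[(2R)-2-(TBS-oxy)-4-(trimethylsilyl)but-3-yn-1-yl]-6-[(TBDPS-oxy)methyl]octa-2,6-dienal | O=C/C(C[C@@H](O[Si](C)(C)C(C)(C)C)C#C[Si](C)(C)C)=C/CC/C(CO[Si](c1ccccc1)(c1ccccc1)C(C)(C)C)=C\COCc1ccc(OC)cc1 | intermediate
19 | dimethyl acetal of 18 | COC(OC)/C(C[C@@H](O[Si](C)(C)C(C)(C)C)C#C[Si](C)(C)C)=C/CC/C(CO[Si](c1ccccc1)(c1ccccc1)C(C)(C)C)=C\COCc1ccc(OC)cc1 | intermediate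
20 | 19 with the alkyne terminus as C≡C–H | COC(OC)/C(C[C@@H](O[Si](C)(C)C(C)(C)C)C#C)=C/CC/C(CO[Si](c1ccccc1)(c1ccccc1)C(C)(C)C)=C\COCc1ccc(OC)cc1 | intermediate
21 | terminal allene: 20 with C≡C–H homologated to CH=C=CH2 | COC(OC)/C(C[C@@H](O[Si](C)(C)C(C)(C)C)C=C=C)=C/CC/C(CO[Si](c1ccccc1)(c1ccccc1)C(C)(C)C)=C\COCc1ccc(OC)cc1 | intermediate
22 | (2E,6E)-8,8-dimethoxy-7-[(2R)-2-(TBS-oxy)penta-3,4-dien-1-yl]-3-[(TBDPS-oxy)methyl]octa-2,6-dien-1-ol | COC(OC)/C(C[C@@H](O[Si](C)(C)C(C)(C)C)C=C=C)=C/CC/C(CO[Si](c1ccccc1)(c1ccccc1)C(C)(C)C)=C\CO | intermediate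
23 | (2E,6E)-8,8-dimethoxy-7-[(2R)-2-(TBS-oxy)penta-3,4-dien-1-yl]-3-[(TBDPS-oxy)methyl]octa-2,6-dienal | COC(OC)/C(C[C@@H](O[Si](C)(C)C(C)(C)C)C=C=C)=C/CC/C(CO[Si](c1ccccc1)(c1ccccc1)C(C)(C)C)=C\C=O | intermediate
24 | nickelalactone from CO2 and the C11=C13 bond of 23 (ring Ni–C13H2–C11–C12(=O)–O; C11=C7 with C8 trans to C13) | O=C1O[Ni]C/C1=C/[C@H](O[Si](C)(C)C(C)(C)C)C/C(C(OC)OC)=C\CC/C(CO[Si](c1ccccc1)(c1ccccc1)C(C)(C)C)=C\C=O | intermediate
25 | 2-[(1S,2R,3E,7E,10R)-8-(dimethoxymethyl)-2-hydroxy-10-(TBS-oxy)-4-[(TBDPS-oxy)methyl]cyclodeca-3,7-dien-1-yl]prop-2-enoic acid | C=C(C(O)=O)[C@H]1[C@H](O)/C=C(/CO[Si](c2ccccc2)(c2ccccc2)C(C)(C)C)CC/C=C(/C(OC)OC)C[C@H]1O[Si](C)(C)C(C)(C)C | intermediate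
26 | (3aS,4R,6E,10E,11aR)-6-(dimethoxymethyl)-3-methylidene-4-(TBS-oxy)-10-[(TBDPS-oxy)methyl]-3a,4,5,8,9,11a-hexahydrocyclodeca[b]furan-2(3H)-one | C=C1C(=O)O[C@@H]2/C=C(/CO[Si](c3ccccc3)(c3ccccc3)C(C)(C)C)CC/C=C(/C(OC)OC)C[C@@H](O[Si](C)(C)C(C)(C)C)[C@@H]12 | intermediate
27 | (3aR,4R,6E,10E,11aR)-6-(dimethoxymethyl)-4-hydroxy-3-methylidene-10-[(TBDPS-oxy)methyl]-3a,4,5,8,9,11a-hexahydrocyclodeca[b]furan-2(3H)-one | C=C1C(=O)O[C@@H]2/C=C(/CO[Si](c3ccccc3)(c3ccccc3)C(C)(C)C)CC/C=C(/C(OC)OC)C[C@@H](O)[C@@H]12 | intermediate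
28 | (2R)-2-methylbutanoic acid | CC[C@@H](C)C(=O)O | starting material
29 | (2R)-2-methylbutanoate of 27 at O8 | C=C1C(=O)O[C@@H]2/C=C(/CO[Si](c3ccccc3)(c3ccccc3)C(C)(C)C)CC/C=C(/C(OC)OC)C[C@@H](OC(=O)[C@H](C)CC)[C@@H]12 | intermediate
30 | (3aR,4R,6E,10E,11aR)-6-formyl-10-(hydroxymethyl)-3-methylidene-2-oxo-2,3,3a,4,5,8,9,11a-octahydrocyclodeca[b]furan-4-yl (2R)-2-methylbutanoate | C=C1C(=O)O[C@@H]2/C=C(/CO)CC/C=C(/C=O)C[C@@H](OC(=O)[C@H](C)CC)[C@@H]12 | target

**Count**

Total steps: 20. Longest linear sequence: 17 steps (steps 4–8, then 9–20).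

**Steps most likely to fail**

Step 16 (Proposed new method). The ten-membered closure may be too slow, so that the allylnickel carboxylate is protonated or oligomerises, or C6 may add to the wrong face of C7. The fallback uses known chemistry, the chromium-mediated intramolecular allylation of an aldehyde by a 2-(bromomethyl)acrylate, a Nozaki–Hiyama–Kishi-type closure known for α-methylene lactones on medium rings. It sets out from 20. Deprotonation with n-BuLi and methyl chloroformate should give ynoate F1 (C11–C12 made by acetylide acylation). 1,4-Hydroalumination with i-Bu2AlH/HMPA and trapping of the α-aluminio acrylate with formaldehyde should give 2-(hydroxymethyl)enoate F2, and Appel bromination (CBr4, PPh3) the allylic bromide F3. DDQ should then give alcohol F4 and Dess–Martin oxidation the bromo enal F5. CrCl2 in THF at high dilution should close C6–C7, and the hydroxy ester should lactonise to 26, where the route is rejoined.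

Step 5. The α-branched phosphonate may give poor E/Z control at C4=C5. The fallback sets out from 10. Morita–Baylis–Hillman reaction with methyl acrylate (DABCO) should give adduct F6 and acetylation the acetate F7. Copper-catalysed SN2′ displacement with (1,3-dioxolan-2-ylmethyl)magnesium bromide should give the (E)-enoate F8, and i-Bu2AlH reduction should give 12.

Step 18. The primary TBDPS ether or the acetal may be lost along with the TBS group, or the lactone may migrate from O6 to the freed O8. The fallback sets out from 26. TBAF/AcOH should remove both silyl groups to give diol F9, and silylation of the primary allylic hydroxyl alone (TBSCl, imidazole, −20 °C) the silyl ether F10. Steglich esterification with 28 should give ester F11, and aqueous HF in MeCN should then give 30.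

**Further compounds**

F1 | step 16 | methyl ynoate from 20 (C≡C–CO2Me at C11) | COC(=O)C#C[C@H](O[Si](C)(C)C(C)(C)C)C/C(C(OC)OC)=C\CC/C(CO[Si](c1ccccc1)(c1ccccc1)C(C)(C)C)=C\COCc1ccc(OC)cc1
F2 | step 16 | methyl 2-(hydroxymethyl)alk-2-enoate from F1 (C7=C11 geometry immaterial) | COC(=O)C(CO)=C[C@H](O[Si](C)(C)C(C)(C)C)C/C(C(OC)OC)=C\CC/C(CO[Si](c1ccccc1)(c1ccccc1)C(C)(C)C)=C\COCc1ccc(OC)cc1
F3 | step 16 | methyl 2-(bromomethyl)alk-2-enoate from F2 | COC(=O)C(CBr)=C[C@H](O[Si](C)(C)C(C)(C)C)C/C(C(OC)OC)=C\CC/C(CO[Si](c1ccccc1)(c1ccccc1)C(C)(C)C)=C\COCc1ccc(OC)cc1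
F4 | step 16 | F3 with the PMB ether cleaved (C6 alcohol) | COC(=O)C(CBr)=C[C@H](O[Si](C)(C)C(C)(C)C)C/C(C(OC)OC)=C\CC/C(CO[Si](c1ccccc1)(c1ccccc1)C(C)(C)C)=C\CO
F5 | step 16 | bromo enal (C6 aldehyde) from F4 | COC(=O)C(CBr)=C[C@H](O[Si](C)(C)C(C)(C)C)C/C(C(OC)OC)=C\CC/C(CO[Si](c1ccccc1)(c1ccccc1)C(C)(C)C)=C\C=O
F6 | step 5 | methyl 3-hydroxy-2-methylidene-4-(PMB-oxy)butanoate (racemic) | COC(=O)C(=C)C(O)COCc1ccc(OC)cc1
F7 | step 5 | methyl 3-acetoxy-2-methylidene-4-(PMB-oxy)butanoate (racemic) | COC(=O)C(=C)C(OC(C)=O)COCc1ccc(OC)cc1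
F8 | step 5 | methyl (2E)-2-[2-(1,3-dioxolan-2-yl)ethyl]-4-(PMB-oxy)but-2-enoate | COC(=O)/C(CCC1OCCO1)=C/COCc1ccc(OC)cc1
F9 | step 18 | 8,15-diol from 26 (both silyl groups removed) | C=C1C(=O)O[C@@H]2/C=C(/CO)CC/C=C(/C(OC)OC)C[C@@H](O)[C@@H]12
F10 | step 18 | 15-O-TBS ether of F9 | C=C1C(=O)O[C@@H]2/C=C(/CO[Si](C)(C)C(C)(C)C)CC/C=C(/C(OC)OC)C[C@@H](O)[C@@H]12
F11 | step 18 | (2R)-2-methylbutanoate of F10 at O8 | C=C1C(=O)O[C@@H]2/C=C(/CO[Si](C)(C)C(C)(C)C)CC/C=C(/C(OC)OC)C[C@@H](OC(=O)[C@H](C)CC)[C@@H]12
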